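The numbers were set for the occasion; no experiment stands behind them.

We follow the partner.

    substrate + partner → mono adduct (k1 = 0.048 M⁻¹ s⁻¹)
    partner + double product → triple product (k2 = 0.12 M⁻¹ s⁻¹)
    partner + mono adduct → double product (k3 = 0.097 M⁻¹ s⁻¹)
    partner → decomposed reagent (k4 = 0.0025 s⁻¹)

substrate 0.20 M; partner 3.00 equiv; time 50 min

* conversion of substrate at 50 min
* amount of mono adduct at 50 min, in percent of the substrate charged
* amount of triple product at 50 min, in percent of the substrate charged
* amount of double product at 50 min, in percent of the substrate charged

Partner is the limiting reagent, and one quantity keeps its ledger: the partner exposure, the area under c partner against time. Each addition is first order in this exposure, and the decomposed reagent formed is the decomposition constant times it. Decomposition by itself has a half-life of 4.6 min, shorter than 50 min, and leaves 0.0553% of the partner over that time. So the exposure stops growing at a finite value, which the books must find.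

Our own trial sets the first rate constant times the exposure to 2.3, which gives a partner exposure of 47.9 M·s. The chain then holds substrate 10.0%, mono adduct 8.88%, double product 10.2% and triple product 70.9%.

Now the entries. Making mono adduct takes 0.180 M of partner, making double product 0.162 M, making triple product 0.142 M, and decomposition 0.120 M. These sum to 0.604 M against a charge of 0.600 M. We have overspent by 0.00400 M, so our exposure is slightly high, and we commit to these shares as they stand.

The forecast, reasoning that “the outcome depends only on the total partner exposure”, gives 89.8% conversion, with 9.1% mono adduct, 70.4% triple product and 10.3% double product.

The simulation gives 89.7% conversion, with 9.07% mono adduct, 70.3% triple product and 10.3% double product. In this flask, each addition had done half of its turnover up to 50 min by 0.406 min for mono adduct, 0.808 min for double product and 1.19 min for triple product, and partner stood at 3.78% of its charge after 5.00 min. Partner in this flask stood at 0% of its charge after 25.0 min, and the shares moved 0 percentage points over the second half of the time. The 0.119 M of decomposed reagent in this flask reads as an exposure of 47.4 M·s, beside our 47.9 M·s. The neighbour with 1.20 equiv of partner holds 0.0411 M of decomposed reagent, an exposure of 16.5 M·s, about a third of ours. That exposure gives 45.4% substrate, and the neighbour holds 45.4%.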